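**Plan**

1. Numbering (eremophilane type, used for all intermediates): ring A = C1–C5 + C10, ring B = C5–C10, C11–C13 = isopropenyl on C7, C14 = methyl on C5, C15 = methyl on C4; β is the face of C14.
2. Cuts: first the two acyl C–O bonds at O3 and O9 (the (Z)-olefins traced to alkynes); then C3 back to an enone/allylic silyl ether and C15 back to an ester; then the ring-A bonds C5–C10 and C3–C4 together, which opens both rings to an acyclic triene; last C4=C5, C7–C11, C6=C7 and C1=C2, leaving 2-deoxy-D-ribose (sugar C1, C2, C3, C4, C5 = C1, C10, C9, C8, C7).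
3. Enabling feature: the fusion bond C5–C10 and the bond C3–C4 lie 1,4 to each other in ring A, bridged by C1–C2 and flanked by the C3 oxygen. Ring A is therefore the cyclohexene of a C10=C1–C2=C3–OSi diene and a C4=C5 enoate, and C6–C9 of ring B, which carry the C7, C8 and C9 substituents, are the four-atom tether.
4. Forward order: the chain is joined linearly on the sugar (C1=C2 by cross-metathesis, C6=C7 by Wittig reaction, C7–C11 by conjugate addition, C4=C5 by Horner–Wadsworth–Emmons reaction). The silyloxydiene is then unveiled, rings A and B close together in one intramolecular Diels–Alder step, and C15, C3 and the hydroxyls are adjusted afterwards.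
5. Stereochemistry: C8 and C9 are C4 and C3 of the sugar; C7 comes from anti 1,2-induction by C8; C5, C10 and C4 come from the cycloaddition (chair tether, endo ester, (E)-enoate); C3 from a thermodynamically controlled ketone reduction; both (Z)-enoates from Lindlar reduction.

Key step: step 10

Remark: the C1=C2 olefin made in step 3 is written as (E); its geometry is taken to be irrelevant because this bond becomes the central single bond of the diene in step 9 (TBS = tert-butyldimethylsilyl, TMS = trimethylsilyl).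

**Route**

Step 1
Reactants: 1 2-deoxy-D-ribose
Product: 2 2-deoxy-3,4-O-isopropylidene-D-erythro-pentopyranose (lactol; anomer mixture)
Conditions: 2-methoxypropene, PPTS (cat.), EtOAc, rt
Reagents that add atoms: 2-methoxypropene, COC(C)=C
Why: Acid-catalysed acetonide formation with an enol ether under thermodynamic control, in which only the cis-3,4-diol of the pyranose can close a five-membered dioxolane while O5 and C1 stay tied in the lactol; no stereocentre of the skeleton is formed or disturbed.

Step 2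
Reactants: 2 lactol acetonide
Product: 4 [(4R,5S)-5-allyl-2,2-dimethyl-1,3-dioxolan-4-yl]methanol, via open-chain hydroxy aldehyde 3 (not isolated)
Conditions: Ph3PCH3Br (2.5 equiv), KOtBu (2.4 equiv), THF, 0 °C → rt
Reagents that add atoms: methyltriphenylphosphonium bromide, C[P+](c1ccccc1)(c1ccccc1)c1ccccc1.[Br-]
Why: Wittig methylenation of a lactol through its ring-opened aldehyde tautomer (excess ylide absorbs the hydroxyl proton), which frees the sugar C5 hydroxyl and turns sugar C1 into a vinyl group without touching either stereocentre.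

Step 3
Reactants: 4 allyl dioxolane alcohol; 5 allyloxy(tert-butyl)dimethylsilane
Product: 6 [(4R,5S)-5-[(2E)-4-(TBSO)but-2-en-1-yl]-2,2-dimethyl-1,3-dioxolan-4-yl]methanol
Conditions: 5 (4 equiv), second-generation Grubbs catalyst (H2IMes)(PCy3)Cl2Ru=CHPh (3 mol%), CH2Cl2, 40 °C
Reagents that add atoms: allyloxy(tert-butyl)dimethylsilane (5), C=CCO[Si](C)(C)C(C)(C)C
Why: Olefin cross-metathesis between two unhindered terminal alkenes, with the silyl ether partner in excess, installs C2 and C3 together with the C3 oxygen; the free alcohol and the acetonide are tolerated and no stereocentre is involved.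

Step 4
Reactants: 6 allylic silyl ether alcohol; 7 1-(triphenylphosphoranylidene)propan-2-one
Product: 9 (3E)-4-[(4R,5S)-5-[(2E)-4-(TBSO)but-2-en-1-yl]-2,2-dimethyl-1,3-dioxolan-4-yl]but-3-en-2-one, via α-alkoxy aldehyde 8 (not isolated)
Conditions: Dess–Martin periodinane, NaHCO3, CH2Cl2, 0 °C → rt; then 7, rt
Reagents that add atoms: 1-(triphenylphosphoranylidene)propan-2-one (7), CC(=O)C=P(c1ccccc1)(c1ccccc1)c1ccccc1
Why: One-pot Dess–Martin oxidation and Wittig olefination, in which the configurationally labile α-alkoxy aldehyde is trapped as it forms by the stabilised ylide to give the (E)-enone (C6=C7) with the dioxolane centres intact.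

Step 5
Reactants: 9 enone; 10 isopropenylmagnesium bromide
Product: 12 (4S)-4-[(4R,5S)-5-[(2E)-4-(TBSO)but-2-en-1-yl]-2,2-dimethyl-1,3-dioxolan-4-yl]-5-methylhex-5-en-2-one, via trimethylsilyl enol ether 11 (not isolated)
Conditions: 10 (1.5 equiv), CuBr·SMe2 (10 mol%), TMSCl (2 equiv), THF, −78 °C; then aq. citric acid, THF, 0 °C
Reagents that add atoms: isopropenylmagnesium bromide (10), C=C(C)[Mg]Br
Why: TMSCl-accelerated copper-catalysed conjugate addition of a Grignard reagent to a γ-alkoxy (E)-enone, in which the organocopper attacks anti to the C8–O bond held perpendicular to the π system (modified Felkin–Anh model) and so sets C7 as (S), isopropenyl anti to O8; the enol silane is hydrolysed on work-up.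

Step 6
Reactants: 12 methyl ketone; 13 trimethyl phosphonoacetate
Product: 14 methyl (2E,5S)-5-[(4R,5S)-5-[(2E)-4-(TBSO)but-2-en-1-yl]-2,2-dimethyl-1,3-dioxolan-4-yl]-3,6-dimethylhepta-2,6-dienoate
Conditions: 13, NaH, THF, 0 → 65 °C; minor (2Z)-isomer removed by chromatography
Reagents that add atoms: trimethyl phosphonoacetate (13), COC(=O)CP(=O)(OC)OC
Why: Horner–Wadsworth–Emmons olefination of a methyl ketone, whose reversible addition step favours the (E)-enoate with the ester trans to the larger CH2 branch; C7 is β to the carbonyl and cannot epimerise.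

Step 7
Reactants: 14 silyl ether enoate
Product: 15 methyl (2E,5S)-5-[(4R,5S)-5-[(2E)-4-hydroxybut-2-en-1-yl]-2,2-dimethyl-1,3-dioxolan-4-yl]-3,6-dimethylhepta-2,6-dienoate
Conditions: Bu4NF (1.1 equiv), THF, 0 °C
Reagents that add atoms: none
Why: Fluoride-mediated desilylation of the only silyl ether, to which the ester, the acetonide and the alkenes are inert at 0 °C.

Step 8
Reactants: 15 allylic alcohol
Product: 16 methyl (2E,5S)-5-[(4R,5S)-2,2-dimethyl-5-[(2E)-4-oxobut-2-en-1-yl]-1,3-dioxolan-4-yl]-3,6-dimethylhepta-2,6-dienoate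
Conditions: MnO2 (excess), CH2Cl2, rt
Reagents that add atoms: none
Why: MnO2 oxidation, selective for the allylic alcohol, gives the enal without touching the enoate or the isolated alkenes; any (2Z)-enal from the minor olefin isomer is of no consequence for the next step.

Step 9
Reactants: 16 enal
Product: 17 methyl (2E,5S)-5-[(4R,5S)-5-[(1E,3E)-4-(TBSO)buta-1,3-dien-1-yl]-2,2-dimethyl-1,3-dioxolan-4-yl]-3,6-dimethylhepta-2,6-dienoate
Conditions: TBSOTf (1.2 equiv), Et3N (2.5 equiv), Et2O, −78 → 0 °C
Reagents that add atoms: tert-butyldimethylsilyl trifluoromethanesulfonate, CC(C)(C)[Si](C)(C)OS(=O)(=O)C(F)(F)F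
Why: Soft enolisation (O-silylation of the enal, then removal of a C10 proton by Et3N) gives the 1-silyloxy-1,3-diene; the s-trans oxocarbenium ion leads to the (E)-enol ether, allylic strain places C9 trans on the new C10=C1 bond, and the fast silyl triflate pathway avoids a free dienolate that could expel the C9 alkoxide.

Step 10
Reactants: 17 silyloxy trienoate
Product: 18 methyl 3β-(TBSO)-7α-isopropenyl-8α,9α-(isopropylidenedioxy)-5β-methyl-10α-H-octal-1-ene-4β-carboxylate (trans-fused)
Conditions: Et2AlCl (1.5 equiv), CH2Cl2, −78 → −20 °C; aq. NaHCO3/KNaC4H4O6 work-up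
Reagents that add atoms: none
Why: Et2AlCl binds the ester carbonyl of 17, and the silyloxydiene adds to the activated enoate in a concerted but strongly asynchronous [4+2] cycloaddition in which the nucleophilic diene terminus C10 bonds to the β-carbon C5 ahead of C3–C4. The closest known reaction type is the Lewis-acid-promoted intramolecular Diels–Alder reaction of terminally activated 1,7,9-decatrienes (2,8,10-trienoates) carrying an oxygenated diene. Ring A (C10–C1–C2–C3–C4–C5) closes as the six-membered cycloaddition ring, and ring B (C5–C10) closes in the same event as the six-membered tether ring, its atoms C6–C9 folding into a chair. C5 and C10 (5β-methyl, 10α-H, trans fusion) are fixed by the ester-endo/tether-exo transition state on the diene face dictated by that chair (C7 isopropenyl and O9 equatorial, the cis-acetonide spanning axial O8 and equatorial O9); C4 (β-ester, cis to C14) follows stereospecifically from the (E)-enoate, and C3 (β-OTBS, erased later) from the (E,E)-diene together with endo addition. The step needs endo and π-facial selectivity: the aluminium-bound ester seeks the endo position, and the alternative chair would set the isopropenyl group and O9 syn-axial to C14. Regiochemistry is enforced by the tether and matches the polarity of the silyloxydiene.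

Step 11
Reactants: 18 cycloadduct ester
Product: 19 [3β-(TBSO)-7α-isopropenyl-8α,9α-(isopropylidenedioxy)-5β-methyl-10α-H-octal-1-en-4β-yl]methanol
Conditions: LiAlH4, Et2O, 0 °C
Reagents that add atoms: none
Why: LiAlH4 reduction of the hindered ester to the primary alcohol at C15, with silyl ether, acetonide and alkenes inert and C4 untouched because no enolate is formed.

Step 12
Reactants: 19 primary alcohol
Product: 20 [3β-(TBSO)-7α-isopropenyl-8α,9α-(isopropylidenedioxy)-5β-methyl-10α-H-octal-1-en-4β-yl]methyl methanesulfonate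
Conditions: MsCl, Et3N, CH2Cl2, 0 °C
Reagents that add atoms: methanesulfonyl chloride, CS(=O)(=O)Cl
Why: Sulfonylation of the only free hydroxyl (via sulfene) activates C15 for hydride displacement.

Step 13
Reactants: 20 mesylate
Product: 21 3β-(TBSO)-7α-isopropenyl-8α,9α-(isopropylidenedioxy)-4β,5β-dimethyl-10α-H-octal-1-ene
Conditions: LiEt3BH (4 equiv), THF, 0 → 65 °C
Reagents that add atoms: none
Why: SN2 displacement of the primary mesylate by the strongly nucleophilic hydride LiEt3BH, chosen because it reduces β-branched sulfonates, turns C15 into the C4 methyl group without affecting the C4 configuration.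

Step 14
Reactants: 21 allylic silyl ether
Product: 22 7α-isopropenyl-8α,9α-(isopropylidenedioxy)-4β,5β-dimethyl-10α-H-octal-1-en-3β-ol
Conditions: Bu4NF, THF, rt → 45 °C
Reagents that add atoms: none
Why: Fluoride cleavage of the secondary allylic silyl ether, with gentle warming to offset hindrance by the C4 methyl group.

Step 15
Reactants: 22 allylic alcohol
Product: 23 7α-isopropenyl-8α,9α-(isopropylidenedioxy)-4β,5β-dimethyl-10α-H-octal-1-en-3-one
Conditions: Dess–Martin periodinane, NaHCO3, CH2Cl2, rt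
Reagents that add atoms: none
Why: Dess–Martin oxidation under buffered, non-epimerising conditions gives the C3 enone and erases the C3 centre set in step 10.

Step 16
Reactants: 23 enone
Product: 26 7α-isopropenyl-8α,9α-(isopropylidenedioxy)-4β,5β-dimethyl-10α-H-decalin-3α-ol, via lithium enolate 24 (not isolated), via saturated ketone 25 (not isolated)
Conditions: Li (excess), liq. NH3/THF, −78 °C; then EtOH, −78 → −33 °C; NH4Cl
Reagents that add atoms: none
Why: Birch-type dissolving-metal reduction first gives the C2=C3 lithium enolate (isopropenyl and acetonide are inert), ethanol then releases the ketone in the presence of excess lithium, and thermodynamically controlled ketyl reduction sets the equatorial 3α-alcohol, which small hydrides would not favour because axial C14 blocks the β face; C4 remains the more stable equatorial β-methyl epimer.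

Step 17
Reactants: 26 acetonide alcohol
Product: 27 7α-isopropenyl-4β,5β-dimethyl-10α-H-decalin-3α,8α,9α-triol
Conditions: AcOH/H2O (4:1), 40 °C
Reagents that add atoms: none
Why: Mild aqueous acid hydrolyses the cis-fused dioxolane, conditions under which the 1,1-disubstituted alkene is not protonated.

Step 18
Reactants: 27 triol; 28 hex-2-ynoic acid
Product: 29 8α-hydroxy-7α-isopropenyl-4β,5β-dimethyl-10α-H-decalin-3α,9α-diyl bis(hex-2-ynoate)
Conditions: 28 (2.3 equiv), N,N'-diisopropylcarbodiimide (2.3 equiv), DMAP (0.1 equiv), CH2Cl2, −20 → 0 °C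
Reagents that add atoms: hex-2-ynoic acid (28), CCCC#CC(=O)O
Why: Steglich esterification should acylate the two equatorial hydroxyls (C3, C9) ahead of the axial C8 hydroxyl, which is flanked by the C7 isopropenyl group and deactivated further once O9 is esterified (the reactivity order of cis-1,2-diols on six-membered rings); the ynoic acid is used because a (Z)-enoic acid could isomerise during activation.

Step 19
Reactants: 29 bis-ynoate
Product: 30 8α-hydroxy-7α-isopropenyl-4β,5β-dimethyl-10α-H-decalin-3α,9α-diyl bis[(2Z)-hex-2-enoate] (CNP0420276.1)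
Conditions: H2 (1 atm), Lindlar catalyst (Pd on CaCO3 poisoned with Pb(OAc)2), quinoline, EtOAc, rt
Reagents that add atoms: none
Why: Lindlar semi-hydrogenation adds H2 syn to both conjugated alkynes to give the two (Z)-enoates, while quinoline suppresses over-reduction and hydrogenation of the isopropenyl group.

**Compound list**

1 | 2-deoxy-D-ribose | O=CC[C@H](O)[C@H](O)CO | starting material
2 | 2-deoxy-3,4-O-isopropylidene-D-erythro-pentopyranose (anomer mixture) | OC1C[C@@H]2OC(C)(C)O[C@@H]2CO1 | intermediate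
3 | 2-[(4S,5R)-5-(hydroxymethyl)-2,2-dimethyl-1,3-dioxolan-4-yl]acetaldehyde (open-chain tautomer of 2, not isolated) | OC[C@H]1OC(C)(C)O[C@H]1CC=O | intermediate
4 | [(4R,5S)-5-allyl-2,2-dimethyl-1,3-dioxolan-4-yl]methanol | OC[C@H]1OC(C)(C)O[C@H]1CC=C | intermediate
5 | allyloxy(tert-butyl)dimethylsilane | C=CCO[Si](C)(C)C(C)(C)C | starting material
6 | [(4R,5S)-5-[(2E)-4-(tert-butyldimethylsilyloxy)but-2-en-1-yl]-2,2-dimethyl-1,3-dioxolan-4-yl]methanol | OC[C@H]1OC(C)(C)O[C@H]1C/C=C/CO[Si](C)(C)C(C)(C)C | intermediate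
7 | 1-(triphenylphosphoranylidene)propan-2-one | CC(=O)C=P(c1ccccc1)(c1ccccc1)c1ccccc1 | starting material
8 | (4S,5S)-5-[(2E)-4-(tert-butyldimethylsilyloxy)but-2-en-1-yl]-2,2-dimethyl-1,3-dioxolane-4-carbaldehyde (not isolated) | O=C[C@H]1OC(C)(C)O[C@H]1C/C=C/CO[Si](C)(C)C(C)(C)C | intermediate
9 | (3E)-4-[(4R,5S)-5-[(2E)-4-(tert-butyldimethylsilyloxy)but-2-en-1-yl]-2,2-dimethyl-1,3-dioxolan-4-yl]but-3-en-2-one | CC(=O)/C=C/[C@H]1OC(C)(C)O[C@H]1C/C=C/CO[Si](C)(C)C(C)(C)C | intermediate
10 | isopropenylmagnesium bromide | C=C(C)[Mg]Br | starting material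
11 | trimethylsilyl enol ether of 12 (C5=C6 enol ether, geometry not defined; not isolated) | C=C(C)[C@H](C=C(C)O[Si](C)(C)C)[C@H]1OC(C)(C)O[C@H]1C/C=C/CO[Si](C)(C)C(C)(C)C | intermediate
12 | (4S)-4-[(4R,5S)-5-[(2E)-4-(tert-butyldimethylsilyloxy)but-2-en-1-yl]-2,2-dimethyl-1,3-dioxolan-4-yl]-5-methylhex-5-en-2-one | C=C(C)[C@H](CC(C)=O)[C@H]1OC(C)(C)O[C@H]1C/C=C/CO[Si](C)(C)C(C)(C)C | intermediate
13 | trimethyl phosphonoacetate | COC(=O)CP(=O)(OC)OC | starting material
14 | methyl (2E,5S)-5-[(4R,5S)-5-[(2E)-4-(tert-butyldimethylsilyloxy)but-2-en-1-yl]-2,2-dimethyl-1,3-dioxolan-4-yl]-3,6-dimethylhepta-2,6-dienoate | C=C(C)[C@H](C/C(C)=C/C(=O)OC)[C@H]1OC(C)(C)O[C@H]1C/C=C/CO[Si](C)(C)C(C)(C)C | intermediate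
15 | methyl (2E,5S)-5-[(4R,5S)-5-[(2E)-4-hydroxybut-2-en-1-yl]-2,2-dimethyl-1,3-dioxolan-4-yl]-3,6-dimethylhepta-2,6-dienoate | C=C(C)[C@H](C/C(C)=C/C(=O)OC)[C@H]1OC(C)(C)O[C@H]1C/C=C/CO | intermediate
16 | methyl (2E,5S)-5-[(4R,5S)-2,2-dimethyl-5-[(2E)-4-oxobut-2-en-1-yl]-1,3-dioxolan-4-yl]-3,6-dimethylhepta-2,6-dienoate | C=C(C)[C@H](C/C(C)=C/C(=O)OC)[C@H]1OC(C)(C)O[C@H]1C/C=C/C=O | intermediate
17 | methyl (2E,5S)-5-[(4R,5S)-5-[(1E,3E)-4-(tert-butyldimethylsilyloxy)buta-1,3-dien-1-yl]-2,2-dimethyl-1,3-dioxolan-4-yl]-3,6-dimethylhepta-2,6-dienoate | C=C(C)[C@H](C/C(C)=C/C(=O)OC)[C@H]1OC(C)(C)O[C@H]1/C=C/C=C/O[Si](C)(C)C(C)(C)C | intermediate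
18 | methyl 3β-(tert-butyldimethylsilyloxy)-7α-isopropenyl-8α,9α-(isopropylidenedioxy)-5β-methyl-10α-H-octal-1-ene-4β-carboxylate (trans-fused) | C=C(C)[C@@H]1C[C@]2(C)[C@@H](C(=O)OC)[C@@H](O[Si](C)(C)C(C)(C)C)C=C[C@H]2[C@@H]3OC(C)(C)O[C@H]13 | intermediate
19 | [3β-(tert-butyldimethylsilyloxy)-7α-isopropenyl-8α,9α-(isopropylidenedioxy)-5β-methyl-10α-H-octal-1-en-4β-yl]methanol | C=C(C)[C@@H]1C[C@]2(C)[C@@H](CO)[C@@H](O[Si](C)(C)C(C)(C)C)C=C[C@H]2[C@@H]3OC(C)(C)O[C@H]13 | intermediate
20 | [3β-(tert-butyldimethylsilyloxy)-7α-isopropenyl-8α,9α-(isopropylidenedioxy)-5β-methyl-10α-H-octal-1-en-4β-yl]methyl methanesulfonate | C=C(C)[C@@H]1C[C@]2(C)[C@@H](COS(C)(=O)=O)[C@@H](O[Si](C)(C)C(C)(C)C)C=C[C@H]2[C@@H]3OC(C)(C)O[C@H]13 | intermediate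
21 | 3β-(tert-butyldimethylsilyloxy)-7α-isopropenyl-8α,9α-(isopropylidenedioxy)-4β,5β-dimethyl-10α-H-octal-1-ene | C=C(C)[C@@H]1C[C@]2(C)[C@@H](C)[C@@H](O[Si](C)(C)C(C)(C)C)C=C[C@H]2[C@@H]3OC(C)(C)O[C@H]13 | intermediate
22 | 7α-isopropenyl-8α,9α-(isopropylidenedioxy)-4β,5β-dimethyl-10α-H-octal-1-en-3β-ol | C=C(C)[C@@H]1C[C@]2(C)[C@@H](C)[C@@H](O)C=C[C@H]2[C@@H]3OC(C)(C)O[C@H]13 | intermediate
23 | 7α-isopropenyl-8α,9α-(isopropylidenedioxy)-4β,5β-dimethyl-10α-H-octal-1-en-3-one | C=C(C)[C@@H]1C[C@]2(C)[C@@H](C)C(=O)C=C[C@H]2[C@@H]3OC(C)(C)O[C@H]13 | intermediate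
24 | lithium C2=C3 enolate of 25 (not isolated) | [Li+].C=C(C)[C@@H]1C[C@]2(C)[C@@H](C)C([O-])=CC[C@H]2[C@@H]3OC(C)(C)O[C@H]13 | intermediate
25 | 7α-isopropenyl-8α,9α-(isopropylidenedioxy)-4β,5β-dimethyl-10α-H-decalin-3-one (not isolated) | C=C(C)[C@@H]1C[C@]2(C)[C@@H](C)C(=O)CC[C@H]2[C@@H]3OC(C)(C)O[C@H]13 | intermediate
26 | 7α-isopropenyl-8α,9α-(isopropylidenedioxy)-4β,5β-dimethyl-10α-H-decalin-3α-ol | C=C(C)[C@@H]1C[C@]2(C)[C@@H](C)[C@H](O)CC[C@H]2[C@@H]3OC(C)(C)O[C@H]13 | intermediate
27 | 7α-isopropenyl-4β,5β-dimethyl-10α-H-decalin-3α,8α,9α-triol | C=C(C)[C@@H]1C[C@]2(C)[C@@H](C)[C@H](O)CC[C@H]2[C@H](O)[C@@H]1O | intermediate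
28 | hex-2-ynoic acid | CCCC#CC(=O)O | starting material
29 | 8α-hydroxy-7α-isopropenyl-4β,5β-dimethyl-10α-H-decalin-3α,9α-diyl bis(hex-2-ynoate) | C=C(C)[C@@H]1C[C@]2(C)[C@@H](C)[C@H](OC(=O)C#CCCC)CC[C@H]2[C@H](OC(=O)C#CCCC)[C@@H]1O | intermediate
30 | 8α-hydroxy-7α-isopropenyl-4β,5β-dimethyl-10α-H-decalin-3α,9α-diyl bis[(2Z)-hex-2-enoate]; (3R,4R,5R,7S,8R,9S,10R) in the numbering above; CNP0420276.1 | C=C(C)[C@@H]1C[C@]2(C)[C@@H](C)[C@H](OC(=O)/C=C\CCC)CC[C@H]2[C@H](OC(=O)/C=C\CCC)[C@@H]1O | target

**Step count and risks**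

Total: 19 steps. Longest linear sequence: 19 steps (1 → 30); the other starting materials enter as purchased compounds.

Steps most likely to fail:

1. Step 10 (key step). The aluminium Lewis acid may cleave the Si–O bond of the dienol ether or, pushed by the silyloxy donor, ionise the allylic C9–O bond of the acetonide before the hindered β,β-disubstituted enoate is attacked. Endo control may also erode if the temperature has to be raised. The fallback uses a silicon-free, less electron-rich diene and also covers the case that 17 proves too labile to handle after step 9. It sets out from enal 16 and comes back at allylic alcohol 22, replacing steps 9–14. Ac2O, Et3N and catalytic DMAP should convert 16 into the (1E,3E)-dienyl acetate F1. Et2AlCl-promoted cycloaddition, which the acetate should tolerate because it cannot be desilylated and assists C9–O ionisation far less, should give the 3β-acetoxy cycloadduct F2. LiAlH4 reduces the ester and removes the acetate to give the diol F3. Selective sulfonylation of the primary hydroxyl (MsCl, 2,4,6-collidine, −20 °C) gives the primary monomesylate F4, and LiEt3BH then delivers 22.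

2. Step 18. Discrimination between the equatorial C9 hydroxyl and the axial C8 hydroxyl may be incomplete, and over-acylation or acyl migration across the cis-diol would give regioisomeric di- and triesters. The fallback acylates O3 and O9 in separate, directed operations; it sets out from alcohol 26 and comes back at bis-ynoate 29. Steglich esterification of 26 with 28, while the acetonide still masks O8 and O9, gives the 3-(hex-2-ynoate) acetonide F5. Aqueous acetic acid releases the 8,9-diol monoester F6. Bu2SnO (toluene, reflux, removal of water) converts the cis-diol into the dibutylstannylene acetal F7, in which the equatorial O9 is the activated oxygen. Hex-2-ynoyl chloride F8 (from 28 with oxalyl chloride and catalytic DMF) then acylates O9, and aqueous work-up gives 29.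

3. Step 5. Facial selectivity may be poor: the (E)-methyl enone can react through s-cis and s-trans conformers, and 1,2-induction by a γ-alkoxy centre is less well documented for enones than for enoates, so the C7 epimer may form in quantity. The fallback changes the acceptor; it sets out from alcohol 6 and comes back at methyl ketone 12. Alcohol 6 is oxidised as in step 4 (aldehyde 8) but trapped with methyl (triphenylphosphoranylidene)acetate to give the (E)-enoate F9, the acceptor class for which anti addition next to a γ-alkoxy centre is most firmly established. Addition of 10 under the CuBr·SMe2/TMSCl conditions gives the silyl ketene acetal F10 and, on work-up, the ester F11. MeNH(OMe)·HCl with iPrMgCl gives the Weinreb amide F12, and MeMgBr then delivers 12.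

**Further compounds**

F1 | step 10 | methyl (2E,5S)-5-[(4R,5S)-5-[(1E,3E)-4-acetoxybuta-1,3-dien-1-yl]-2,2-dimethyl-1,3-dioxolan-4-yl]-3,6-dimethylhepta-2,6-dienoate | C=C(C)[C@H](C/C(C)=C/C(=O)OC)[C@H]1OC(C)(C)O[C@H]1/C=C/C=C/OC(C)=O
F2 | step 10 | methyl 3β-acetoxy-7α-isopropenyl-8α,9α-(isopropylidenedioxy)-5β-methyl-10α-H-octal-1-ene-4β-carboxylate | C=C(C)[C@@H]1C[C@]2(C)[C@@H](C(=O)OC)[C@@H](OC(C)=O)C=C[C@H]2[C@@H]3OC(C)(C)O[C@H]13
F3 | step 10 | 4β-(hydroxymethyl)-7α-isopropenyl-8α,9α-(isopropylidenedioxy)-5β-methyl-10α-H-octal-1-en-3β-ol | C=C(C)[C@@H]1C[C@]2(C)[C@@H](CO)[C@@H](O)C=C[C@H]2[C@@H]3OC(C)(C)O[C@H]13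
F4 | step 10 | [3β-hydroxy-7α-isopropenyl-8α,9α-(isopropylidenedioxy)-5β-methyl-10α-H-octal-1-en-4β-yl]methyl methanesulfonate | C=C(C)[C@@H]1C[C@]2(C)[C@@H](COS(C)(=O)=O)[C@@H](O)C=C[C@H]2[C@@H]3OC(C)(C)O[C@H]13
F5 | step 18 | 7α-isopropenyl-8α,9α-(isopropylidenedioxy)-4β,5β-dimethyl-10α-H-decalin-3α-yl hex-2-ynoate | C=C(C)[C@@H]1C[C@]2(C)[C@@H](C)[C@H](OC(=O)C#CCCC)CC[C@H]2[C@@H]3OC(C)(C)O[C@H]13
F6 | step 18 | 8α,9α-dihydroxy-7α-isopropenyl-4β,5β-dimethyl-10α-H-decalin-3α-yl hex-2-ynoate | C=C(C)[C@@H]1C[C@]2(C)[C@@H](C)[C@H](OC(=O)C#CCCC)CC[C@H]2[C@H](O)[C@@H]1O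
F7 | step 18 | 8α,9α-O-dibutylstannylene acetal of F6 | C=C(C)[C@@H]1C[C@]2(C)[C@@H](C)[C@H](OC(=O)C#CCCC)CC[C@H]2[C@@H]3O[Sn](CCCC)(CCCC)O[C@H]13
F8 | step 18 | hex-2-ynoyl chloride | CCCC#CC(Cl)=O
F9 | step 5 | methyl (2E)-3-[(4R,5S)-5-[(2E)-4-(tert-butyldimethylsilyloxy)but-2-en-1-yl]-2,2-dimethyl-1,3-dioxolan-4-yl]prop-2-enoate | COC(=O)/C=C/[C@H]1OC(C)(C)O[C@H]1C/C=C/CO[Si](C)(C)C(C)(C)C
F10 | step 5 | methyl trimethylsilyl ketene acetal of F11 (geometry not defined) | C=C(C)[C@H](C=C(OC)O[Si](C)(C)C)[C@H]1OC(C)(C)O[C@H]1C/C=C/CO[Si](C)(C)C(C)(C)C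
F11 | step 5 | methyl (3S)-3-[(4R,5S)-5-[(2E)-4-(tert-butyldimethylsilyloxy)but-2-en-1-yl]-2,2-dimethyl-1,3-dioxolan-4-yl]-4-methylpent-4-enoate | C=C(C)[C@H](CC(=O)OC)[C@H]1OC(C)(C)O[C@H]1C/C=C/CO[Si](C)(C)C(C)(C)C
F12 | step 5 | (3S)-3-[(4R,5S)-5-[(2E)-4-(tert-butyldimethylsilyloxy)but-2-en-1-yl]-2,2-dimethyl-1,3-dioxolan-4-yl]-N-methoxy-N,4-dimethylpent-4-enamide | C=C(C)[C@H](CC(=O)N(C)OC)[C@H]1OC(C)(C)O[C@H]1C/C=C/CO[Si](C)(C)C(C)(C)C
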